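**Retrosynthetic overview**

1. The target is a (2R,3R)-dihydroflavonol. The feature used is the acyloin of ring C, C4(=O)–C3H(OH): C4 is bound to ring A, so a ring A aldehyde can act as acyl anion, and C3 is flanked by C2, a benzylic carbon carrying O1 and ring B whose hydrogen becomes acidic once C3 is a ketone.
2. Key disconnection C4–C3: a chiral-carbene-catalysed intramolecular crossed benzoin reaction of the ring A aldehyde onto a C3 keto ester. The tert-butyl carboxylate on C3 is a temporary activating group, so that a racemic open-chain precursor closes ring C and converges on the 2R configuration by dynamic kinetic resolution.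
3. The precursor comes from O1–C2 bond formation (phenoxide opening of a Darzens glycidic ester that carries ring B) and oxidation at C3. The C8 prenyl group comes from a reverse-prenyl ether and an aromatic Claisen rearrangement on a purchased salicylaldehyde.
4. Rings A and B are purchased; ring C is the only ring formed (step 8). The endgame is acidolysis with decarboxylation (C3–H set, 2,3-trans) and chelation-controlled 5-O-demethylation.

Key step: step 8

The route is written for whichever antipode of the triazolium salt gives the 2R series in step 8, both antipodes being made from commercial cis-1-amino-2-indanol.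

**Route**

Step 1
Reactants: 1 2-methylbut-3-en-2-ol
Product: 3 isobutyl 2-methylbut-3-en-2-yl carbonate, via lithium 2-methylbut-3-en-2-olate 2 (not isolated)
Conditions: n-BuLi, THF, −78 °C; then ClCO2i-Bu, −78 °C to rt
Reagents that add atoms: isobutyl chloroformate, CC(C)COC(=O)Cl
Why: Acylation of a pre-formed tertiary lithium alkoxide by a chloroformate is reliable and gives the allylic carbonate needed for step 2; no stereocentre is formed.

Step 2
Reactants: 4 2-hydroxy-4,6-dimethoxybenzaldehyde; 3 isobutyl 2-methylbut-3-en-2-yl carbonate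
Product: 5 2,4-dimethoxy-6-[(2-methylbut-3-en-2-yl)oxy]benzaldehyde
Conditions: Pd(PPh3)4 (5 mol %), THF, 0 °C to rt
Reagents that add atoms: none
Why: Tsuji–Trost O-allylation in which Pd(PPh3)4 ionises the carbonate and the phenoxide, freed by the isobutoxide released, attacks the 1,1-dimethylallyl palladium complex at its more substituted end under kinetic control, giving the tertiary aryl ether; no stereocentre is formed.

Step 3
Reactants: 5 2,4-dimethoxy-6-[(2-methylbut-3-en-2-yl)oxy]benzaldehyde
Product: 6 2-hydroxy-4,6-dimethoxy-3-(3-methylbut-2-en-1-yl)benzaldehyde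
Conditions: PhNEt2, 130 °C
Reagents that add atoms: none
Why: Aromatic Claisen rearrangement: the [3,3] shift can reach only the one free ortho carbon and rearomatisation leaves a 3-methylbut-2-enyl group beside a phenol that is hydrogen-bonded to the aldehyde, while the amine solvent keeps the medium free of acid so that the ortho-prenylphenol does not cyclise.

Step 4
Reactants: 7 3-hydroxy-4-methoxybenzaldehyde (isovanillin)
Product: 8 4-methoxy-3-(methoxymethoxy)benzaldehyde
Conditions: MOMCl, K2CO3, acetone, rt
Reagents that add atoms: chloromethyl methyl ether, COCCl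
Why: Williamson-type O-alkylation of the phenoxide gives a MOM acetal that withstands the basic and oxidative steps 5 to 8 and is cleaved in the acidic step 9.

Step 5
Reactants: 8 4-methoxy-3-(methoxymethoxy)benzaldehyde; 9 tert-butyl chloroacetate
Product: 10 tert-butyl trans-3-[4-methoxy-3-(methoxymethoxy)phenyl]oxirane-2-carboxylate (racemic)
Conditions: KOt-Bu, THF, −10 °C to rt
Reagents that add atoms: none
Why: Darzens glycidic ester condensation (enolate addition to the aldehyde, then ring closure of the chlorohydrin alkoxide) should give mainly the trans epoxide, and its relative configuration is of no consequence because one centre is oxidised in step 7 and the other equilibrates in step 8.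

Step 6
Reactants: 6 2-hydroxy-4,6-dimethoxy-3-(3-methylbut-2-en-1-yl)benzaldehyde; 10 tert-butyl trans-3-[4-methoxy-3-(methoxymethoxy)phenyl]oxirane-2-carboxylate
Product: 11 tert-butyl 3-[2-formyl-3,5-dimethoxy-6-(3-methylbut-2-en-1-yl)phenoxy]-2-hydroxy-3-[4-methoxy-3-(methoxymethoxy)phenyl]propanoate (racemic, relative configuration 2R,3R expected)
Conditions: Cs2CO3 (0.3 equiv), DMF, 60 °C
Reagents that add atoms: none
Why: Base-catalysed SN2 opening of the aryl glycidic ester by the phenoxide at the benzylic carbon, which the para-methoxy group activates while the ester disfavours attack at the neighbouring carbon, forms the O1–C2 bond as in known phenoxide openings of 3-arylglycidic derivatives, and the alkoxide formed regenerates phenoxide so that the base is catalytic.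

Step 7
Reactants: 11 tert-butyl 3-[2-formyl-3,5-dimethoxy-6-(3-methylbut-2-en-1-yl)phenoxy]-2-hydroxy-3-[4-methoxy-3-(methoxymethoxy)phenyl]propanoate
Product: 12 tert-butyl 3-[2-formyl-3,5-dimethoxy-6-(3-methylbut-2-en-1-yl)phenoxy]-3-[4-methoxy-3-(methoxymethoxy)phenyl]-2-oxopropanoate (racemic)
Conditions: Dess–Martin periodinane, CH2Cl2, 0 °C to rt; used without long storage
Reagents that add atoms: none
Why: Dess–Martin oxidation converts the secondary α-hydroxy ester into the α-keto ester under neutral conditions that spare the aldehyde, the prenyl double bond and the MOM ether, and it makes the benzylic centre configurationally labile, as step 8 requires.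

Step 8
Reactants: 12 tert-butyl 3-[2-formyl-3,5-dimethoxy-6-(3-methylbut-2-en-1-yl)phenoxy]-3-[4-methoxy-3-(methoxymethoxy)phenyl]-2-oxopropanoate (racemic)
Product: 13 tert-butyl (2R,3R)-3-hydroxy-5,7-dimethoxy-2-[4-methoxy-3-(methoxymethoxy)phenyl]-8-(3-methylbut-2-en-1-yl)-4-oxo-3,4-dihydro-2H-chromene-3-carboxylate
Conditions: cis-2-(pentafluorophenyl)-5a,10b-dihydro-4H,6H-indeno[2,1-b][1,2,4]triazolo[4,3-d][1,4]oxazin-2-ium tetrafluoroborate (10 mol %; enantiomer chosen for the 2R product), K2CO3 (0.5 equiv), toluene, rt, argon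
Reagents that add atoms: none
Why: The carbene freed from the triazolium salt adds to the ring A formyl group, proton transfer gives the nucleophilic enaminol (acyl anion equivalent at C4), and this attacks the C3 keto group and releases the catalyst, an intramolecular crossed benzoin reaction of the kind known for carbene-catalysed aldehyde–ketone cyclisations to 3-hydroxychroman-4-ones and for dynamic kinetic crossed benzoin additions to racemic β-stereogenic α-keto esters. Ring C closes in the 6-exo-trig mode (C4 attacks the exocyclic C3=O). The C3 configuration is fixed by the chiral carbene, which selects the enaminol face and holds the ketone oxygen through an O–H···O hydrogen bond, and the C2 configuration by dynamic kinetic resolution: the C2–H of 12 lies between an aryl ring, the aryloxy oxygen and the keto ester, so the enantiomers of 12 interconvert through the enol under K2CO3 and only the one that places ring B pseudo-equatorial in the catalyst-bound transition state cyclises fast. The step needs one acyl donor only, and the tert-butyl carboxylate on C3 secures this: a ketone has no formyl hydrogen and can only accept, so no carbene-bound carbanion arises next to the aryloxy leaving group on C2 (which a C3 aldehyde would allow), and the activated ketone should outrun aldol attack of the enol carbon C2 on the hindered aldehyde. Only the C2 outcome has to be high, because C3 is re-formed as a CH centre in step 9; 13 is drawn as the C3 epimer expected from the hydrogen-bonded transition state.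

Step 9
Reactants: 13 tert-butyl (2R,3R)-3-hydroxy-5,7-dimethoxy-2-[4-methoxy-3-(methoxymethoxy)phenyl]-8-(3-methylbut-2-en-1-yl)-4-oxo-3,4-dihydro-2H-chromene-3-carboxylate
Product: 16 (2R,3R)-3-hydroxy-2-(3-hydroxy-4-methoxyphenyl)-5,7-dimethoxy-8-(3-methylbut-2-en-1-yl)-2,3-dihydro-4H-chromen-4-one, via keto acid 14 (not isolated), via enediol 15 (not isolated)
Conditions: 3 M HCl in MeOH–THF, 50 °C, argon (degassed)
Reagents that add atoms: none
Why: Acidolysis removes the tert-butyl ester and the MOM acetal, the β-keto acid 14 loses CO2 through the usual cyclic transition state (β-keto acid decarboxylation) to enediol 15, and ketonisation at C3, which is reversible in the acidic medium, should settle on the more stable 2,3-trans ketol (ring B and 3-OH both equatorial, OH hydrogen-bonded to C4=O) whatever the C3 configuration of 13, C2 not being touched.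

Step 10
Reactants: 16 (2R,3R)-3-hydroxy-2-(3-hydroxy-4-methoxyphenyl)-5,7-dimethoxy-8-(3-methylbut-2-en-1-yl)-2,3-dihydro-4H-chromen-4-one
Product: 17 (2R,3R)-3,5-dihydroxy-2-(3-hydroxy-4-methoxyphenyl)-7-methoxy-8-(3-methylbut-2-en-1-yl)-2,3-dihydro-4H-chromen-4-one (CNP0302743.1)
Conditions: MgI2·OEt2 (excess), THF, 60 °C, argon; then 1 M aq. HCl
Reagents that add atoms: none
Why: Chelation-controlled aryl methyl ether cleavage: magnesium held between C4=O and the peri 5-methoxy oxygen activates only that methyl group for SN2 attack by iodide, a selectivity known for 5-methoxy-8-prenylflavanones, so the 7- and 4'-methoxy groups, the prenyl group and both stereocentres should be kept.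

**Compound list**

1 | 2-methylbut-3-en-2-ol | CC(C)(O)C=C | starting material
2 | lithium 2-methylbut-3-en-2-olate | [Li+].[O-]C(C)(C)C=C | intermediate (not isolated)
3 | isobutyl 2-methylbut-3-en-2-yl carbonate | CC(C)COC(=O)OC(C)(C)C=C | intermediate
4 | 2-hydroxy-4,6-dimethoxybenzaldehyde | O=Cc1c(O)cc(OC)cc1OC | starting material
5 | 2,4-dimethoxy-6-[(2-methylbut-3-en-2-yl)oxy]benzaldehyde | O=Cc1c(OC(C)(C)C=C)cc(OC)cc1OC | intermediate
6 | 2-hydroxy-4,6-dimethoxy-3-(3-methylbut-2-en-1-yl)benzaldehyde | O=Cc1c(O)c(CC=C(C)C)c(OC)cc1OC | intermediate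
7 | 3-hydroxy-4-methoxybenzaldehyde (isovanillin) | O=Cc1ccc(OC)c(O)c1 | starting material
8 | 4-methoxy-3-(methoxymethoxy)benzaldehyde | O=Cc1ccc(OC)c(OCOC)c1 | intermediate
9 | tert-butyl chloroacetate | CC(C)(C)OC(=O)CCl | starting material
10 | tert-butyl trans-3-[4-methoxy-3-(methoxymethoxy)phenyl]oxirane-2-carboxylate, racemic, (2R,3S) enantiomer drawn | CC(C)(C)OC(=O)[C@@H]1O[C@H]1c1ccc(OC)c(OCOC)c1 | intermediate
11 | tert-butyl 3-[2-formyl-3,5-dimethoxy-6-(3-methylbut-2-en-1-yl)phenoxy]-2-hydroxy-3-[4-methoxy-3-(methoxymethoxy)phenyl]propanoate, racemic, (2R,3R) enantiomer drawn | CC(C)(C)OC(=O)[C@H](O)[C@H](Oc1c(C=O)c(OC)cc(OC)c1CC=C(C)C)c1ccc(OC)c(OCOC)c1 | intermediate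
12 | tert-butyl 3-[2-formyl-3,5-dimethoxy-6-(3-methylbut-2-en-1-yl)phenoxy]-3-[4-methoxy-3-(methoxymethoxy)phenyl]-2-oxopropanoate, racemic | CC(C)(C)OC(=O)C(=O)C(Oc1c(C=O)c(OC)cc(OC)c1CC=C(C)C)c1ccc(OC)c(OCOC)c1 | intermediate
13 | tert-butyl (2R,3R)-3-hydroxy-5,7-dimethoxy-2-[4-methoxy-3-(methoxymethoxy)phenyl]-8-(3-methylbut-2-en-1-yl)-4-oxo-3,4-dihydro-2H-chromene-3-carboxylate | COc1ccc([C@H]2Oc3c(CC=C(C)C)c(OC)cc(OC)c3C(=O)[C@]2(C(=O)OC(C)(C)C)O)cc1OCOC | intermediate
14 | (2R,3R)-3-hydroxy-2-(3-hydroxy-4-methoxyphenyl)-5,7-dimethoxy-8-(3-methylbut-2-en-1-yl)-4-oxo-3,4-dihydro-2H-chromene-3-carboxylic acid | COc1ccc([C@H]2Oc3c(CC=C(C)C)c(OC)cc(OC)c3C(=O)[C@]2(C(=O)O)O)cc1O | intermediate (not isolated)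
15 | (2R)-2-(3-hydroxy-4-methoxyphenyl)-5,7-dimethoxy-8-(3-methylbut-2-en-1-yl)-2H-chromene-3,4-diol | COc1ccc([C@H]2Oc3c(CC=C(C)C)c(OC)cc(OC)c3C(O)=C2O)cc1O | intermediate (not isolated)
16 | (2R,3R)-3-hydroxy-2-(3-hydroxy-4-methoxyphenyl)-5,7-dimethoxy-8-(3-methylbut-2-en-1-yl)-2,3-dihydro-4H-chromen-4-one | COc1ccc([C@H]2Oc3c(CC=C(C)C)c(OC)cc(OC)c3C(=O)[C@@H]2O)cc1O | intermediate
17 | (2R,3R)-3,5-dihydroxy-2-(3-hydroxy-4-methoxyphenyl)-7-methoxy-8-(3-methylbut-2-en-1-yl)-2,3-dihydro-4H-chromen-4-one (CNP0302743.1) | COc1ccc([C@H]2Oc3c(CC=C(C)C)c(OC)cc(O)c3C(=O)[C@@H]2O)cc1O | target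

**Step count and risks**

Total steps: 10. Longest linear sequence: 8 steps (1 → 3 → 5 → 6 → 11 → 12 → 13 → 16 → 17; steps 1, 2, 3, 6, 7, 8, 9, 10).

Steps most likely to fail:

1. Step 8. Carbene addition to the doubly ortho-oxygenated, electron-rich formyl group may be slow, so that base-induced aldol attack of the enolised keto ester (through C2) on the aldehyde, or an unselective resolution, takes over. Fallback: ring C is closed through O1–C2 instead, by cyclisation of a chalcone epoxide. It sets out from 6 (and uses 8) and returns at 16, replacing steps 6 to 9. MOM protection of 6 (MOMCl, NaH, DMF) gives 4,6-dimethoxy-2-(methoxymethoxy)-3-(3-methylbut-2-en-1-yl)benzaldehyde F1. MeMgBr (THF, 0 °C) gives racemic 1-[4,6-dimethoxy-2-(methoxymethoxy)-3-(3-methylbut-2-en-1-yl)phenyl]ethan-1-ol F2, and Dess–Martin oxidation gives 1-[4,6-dimethoxy-2-(methoxymethoxy)-3-(3-methylbut-2-en-1-yl)phenyl]ethan-1-one F3. Claisen–Schmidt condensation with 8 (KOH, EtOH) gives (E)-1-[4,6-dimethoxy-2-(methoxymethoxy)-3-(3-methylbut-2-en-1-yl)phenyl]-3-[4-methoxy-3-(methoxymethoxy)phenyl]prop-2-en-1-one F4. Juliá–Colonna epoxidation (poly-L-leucine, urea–H2O2, DBU, THF), which does not touch the prenyl double bond, should give [4,6-dimethoxy-2-(methoxymethoxy)-3-(3-methylbut-2-en-1-yl)phenyl]{(2R,3S)-3-[4-methoxy-3-(methoxymethoxy)phenyl]oxiran-2-yl}methanone F5. HCl in MeOH then removes both MOM groups and the freed phenol opens the epoxide at the benzylic carbon with inversion, which should give 16.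

2. Step 9. Kinetic protonation of the enediol on the face away from ring B, followed by slow acid-mediated epimerisation, may leave the 2,3-cis epimer; acid-induced addition to the prenyl double bond and air oxidation of the enediol are further hazards. Fallback: C3 is corrected by stereoinversion instead of equilibration. It sets out from 13 and returns at 16. The acid treatment of step 9 is stopped once decarboxylation is complete and (2R,3S)-3-hydroxy-2-(3-hydroxy-4-methoxyphenyl)-5,7-dimethoxy-8-(3-methylbut-2-en-1-yl)-2,3-dihydro-4H-chromen-4-one F6 is separated. Mitsunobu esterification (4-nitrobenzoic acid, PPh3, DIAD, THF, 0 °C) inverts C3 to (2R,3R)-2-(3-hydroxy-4-methoxyphenyl)-5,7-dimethoxy-8-(3-methylbut-2-en-1-yl)-4-oxo-3,4-dihydro-2H-chromen-3-yl 4-nitrobenzoate F7. Brief methanolysis (K2CO3 cat., MeOH, 0 °C) should return 16.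

3. Step 6. The hindered, hydrogen-bonded phenoxide is a weak nucleophile, so attack at the ester-bearing carbon, base-induced isomerisation of the glycidic ester or elimination of aryloxide from the product may compete. Fallback: the ether is made by alkylation with a bromo keto ester. It sets out from 10 and returns at 12, replacing steps 6 and 7. LiBr–AcOH (THF, rt) opens 10 at the benzylic carbon to racemic tert-butyl 3-bromo-2-hydroxy-3-[4-methoxy-3-(methoxymethoxy)phenyl]propanoate F8. Dess–Martin oxidation gives racemic tert-butyl 3-bromo-3-[4-methoxy-3-(methoxymethoxy)phenyl]-2-oxopropanoate F9. Alkylation of 6 with F9 (K2CO3, acetone, 0 °C) should give 12.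

**Further compounds**

F1 | step 8 | 4,6-dimethoxy-2-(methoxymethoxy)-3-(3-methylbut-2-en-1-yl)benzaldehyde | O=Cc1c(OCOC)c(CC=C(C)C)c(OC)cc1OC
F2 | step 8 | 1-[4,6-dimethoxy-2-(methoxymethoxy)-3-(3-methylbut-2-en-1-yl)phenyl]ethan-1-ol (racemic) | CC(O)c1c(OCOC)c(CC=C(C)C)c(OC)cc1OC
F3 | step 8 | 1-[4,6-dimethoxy-2-(methoxymethoxy)-3-(3-methylbut-2-en-1-yl)phenyl]ethan-1-one | CC(=O)c1c(OCOC)c(CC=C(C)C)c(OC)cc1OC
F4 | step 8 | (E)-1-[4,6-dimethoxy-2-(methoxymethoxy)-3-(3-methylbut-2-en-1-yl)phenyl]-3-[4-methoxy-3-(methoxymethoxy)phenyl]prop-2-en-1-one | O=C(/C=C/c1ccc(OC)c(OCOC)c1)c1c(OCOC)c(CC=C(C)C)c(OC)cc1OC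
F5 | step 8 | [4,6-dimethoxy-2-(methoxymethoxy)-3-(3-methylbut-2-en-1-yl)phenyl]{(2R,3S)-3-[4-methoxy-3-(methoxymethoxy)phenyl]oxiran-2-yl}methanone | O=C(c1c(OCOC)c(CC=C(C)C)c(OC)cc1OC)[C@@H]1O[C@H]1c1ccc(OC)c(OCOC)c1
F6 | step 9 | (2R,3S)-3-hydroxy-2-(3-hydroxy-4-methoxyphenyl)-5,7-dimethoxy-8-(3-methylbut-2-en-1-yl)-2,3-dihydro-4H-chromen-4-one | COc1ccc([C@H]2Oc3c(CC=C(C)C)c(OC)cc(OC)c3C(=O)[C@H]2O)cc1O
F7 | step 9 | (2R,3R)-2-(3-hydroxy-4-methoxyphenyl)-5,7-dimethoxy-8-(3-methylbut-2-en-1-yl)-4-oxo-3,4-dihydro-2H-chromen-3-yl 4-nitrobenzoate | COc1ccc([C@H]2Oc3c(CC=C(C)C)c(OC)cc(OC)c3C(=O)[C@@H]2OC(=O)c4ccc(cc4)[N+](=O)[O-])cc1O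
F8 | step 6 | tert-butyl 3-bromo-2-hydroxy-3-[4-methoxy-3-(methoxymethoxy)phenyl]propanoate (racemic) | CC(C)(C)OC(=O)C(O)C(Br)c1ccc(OC)c(OCOC)c1
F9 | step 6 | tert-butyl 3-bromo-3-[4-methoxy-3-(methoxymethoxy)phenyl]-2-oxopropanoate (racemic) | CC(C)(C)OC(=O)C(=O)C(Br)c1ccc(OC)c(OCOC)c1
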